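**Retrosynthetic overview** (bicycle numbering: C1 benzoyl, C3/C5/C7 prenyl-bearing, C8 CMe2, C9 bridging C=O; C1′–C3′ = prenyl on C7, C1″–C3″ = prenyl on C3)
1. Last disconnection: the C3–C2′ bond of the seven-membered carbocycle C7–C1′–C2′–C3–C2–C1–C8, together with two O2 units (C3′–O–O–C2″ and C3″–OOH), leading back to (1S,5S,7S)-7-epi-nemorosone, a bicyclo[3.3.1]nonane (rings A and B) with three prenyl groups.
2. Enabling feature: the enolised C2–C3–C4 β-diketone of ring B gives a C3-centred radical; the endo prenyl on C7 holds its C2′=C3′ alkene over C3; the prenyl on C3 is placed to capture the first peroxyl radical.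
3. The C7 prenyl group comes from an endo C7–CHO (vinyl addition, deoxygenation, cross-metathesis); the endo aldehyde comes from retro-aldol opening of a temporary adamantane.
4. The adamantane comes from acid-mediated Michael/aldol annulation of a dearomatized acylphloroglucinol, whose only stereocentre (C5) is set by enantioselective alkylative dearomatization of clusiaphenone B.
5. Ring order: ring B (aromatic ring, dearomatized) → ring A plus temporary adamantane ring → adamantane ring opened → seven-membered carbocycle, the last ring of the carbon skeleton, onto which O2 clasps the 1,2-dioxepane in the same operation.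

Key step: step 11

Assumption: the cinchonidinium salt of step 5 is taken to alkylate the ring carbon on the face that gives (6R)-8; should the opposite sense be found, its cinchoninium pseudoenantiomer is used in the same way.

Step 1
Reactants: 1 2,4,6-trihydroxybenzophenone; 2 prenyl bromide
Product: 3 clusiaphenone B
Conditions: prenyl bromide (2.1 equiv in all), 5% aq KOH, 0 °C
Reagents that add atoms: prenyl bromide (second equivalent; the first is reactant 2), CC(C)=CCBr
Why: Twofold C-alkylation of the phloroglucinol polyanion (phenolate C-prenylation) with two equivalents of prenyl bromide, for which the aqueous medium favours C- over O-attack; no stereocentre is formed.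

Step 2
Reactants: 4 diethyl 2-(propan-2-ylidene)malonate
Product: 5 2-(propan-2-ylidene)propane-1,3-diol
Conditions: i-Bu2AlH (DIBAL-H, 4.4 equiv), CH2Cl2, −78 → 0 °C; aq potassium sodium tartrate
Reagents that add atoms: none
Why: DIBAL-H reduction of both conjugated esters in the 1,2-sense (ester to primary alcohol) leaves the tetrasubstituted alkene untouched; no stereocentre.

Step 3
Reactants: 5 2-(propan-2-ylidene)propane-1,3-diol
Product: 6 2-(hydroxymethyl)-3-methylbut-2-enal
Conditions: activated MnO2 (8 equiv), CH2Cl2, 23 °C
Reagents that add atoms: none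
Why: Allylic alcohol oxidation with MnO2 should stop at the mono-aldehyde because the remaining hydroxymethyl group then sits on an electron-poor alkene; no stereocentre.

Step 4
Reactants: 6 2-(hydroxymethyl)-3-methylbut-2-enal
Product: 7 2-(bromomethyl)-3-methylbut-2-enal
Conditions: PBr3 (0.4 equiv), Et2O, −10 °C
Reagents that add atoms: phosphorus tribromide, BrP(Br)Br
Why: Conversion of a primary allylic alcohol into the bromide with PBr3 proceeds under conditions that an enal tolerates; no stereocentre.

Step 5
Reactants: 3 clusiaphenone B; 7 2-(bromomethyl)-3-methylbut-2-enal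
Product: 8 (6R)-dearomatized enal
Conditions: CsOH·H2O (4 equiv), O-allyl-N-(9-anthracenylmethyl)cinchonidinium bromide (10 mol %), 4 Å MS, CH2Cl2, −50 °C; then AcOH
Reagents that add atoms: none
Why: Enantioselective alkylative dearomatization (phase-transfer-catalysed asymmetric C-alkylation), in which the phenolate ion-paired with the chiral ammonium cation attacks the primary allylic bromide (SN2) through one of the two enantiotopic faces of a prenyl-bearing ring carbon, so that the catalyst sets the quaternary stereocentre (later C5).

Step 6
Reactants: 8 (6R)-dearomatized enal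
Product: 10 adamantane alcohol (1-benzoyl-10-hydroxy-8,8-dimethyl-3,5-diprenyladamantane-2,4,9-trione), via bicyclic aldehyde 9 (not isolated)
Conditions: concd HCl, THF, 0 → 23 °C
Reagents that add atoms: none
Why: Acid-mediated Michael/aldol annulation, in which the benzoyl-bearing enol carbon C1 adds reversibly to the protonated β,β-dimethyl enal (C1–C8, ring A) and the prenyl-bearing enol carbon C3 then traps the aldehyde irreversibly as a temporary adamantane; the tether on C5 can bridge one face only, so C1, C3 and C7 follow from C5 (the carbinol carbon forms as a mixture of no consequence).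

Step 7
Reactants: 10 adamantane alcohol
Product: 12 allylic alcohol (C7 1-hydroxyprop-2-enyl compound; both carbinol epimers), via dichlorocerium enolate 11 (not isolated)
Conditions: CH2=CHMgBr (5 equiv), CeCl3 (5 equiv), THF, −78 → 0 °C; aq NH4Cl
Reagents that add atoms: vinylmagnesium bromide, C=C[Mg]Br
Why: The first equivalent of the organocerium reagent deprotonates the hydroxyl group and retro-aldol fragmentation of the resulting alkoxide gives the β-diketone enolate 11, whose liberated formyl group necessarily lies on the C3 face and so fixes the endo configuration at C7; the weakly basic organocerium reagent then adds 1,2 to this aldehyde while the hindered C9 and benzoyl ketones and the enolate-masked C2/C4 carbonyls are spared (the new carbinol centre is uncontrolled and is removed in step 9).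

Step 8
Reactants: 12 allylic alcohol
Product: 13 bis(methyl carbonate)
Conditions: ClCO2Me (3 equiv), pyridine, DMAP (10 mol %), CH2Cl2, 0 °C
Reagents that add atoms: methyl chloroformate, COC(=O)Cl; methyl chloroformate (second equivalent), COC(=O)Cl
Why: O-acylation (carbonate formation) of the secondary allylic alcohol arms it for ionisation, and the acidic enol is masked in the same operation by a second equivalent of the chloroformate; no new stereocentre.

Step 9
Reactants: 13 bis(methyl carbonate)
Product: 15 7-allyl compound, via enol carbonate 14 (not isolated)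
Conditions: Pd(OAc)2 (5 mol %), PBu3 (20 mol %), HCO2H, Et3N, THF, 65 °C; then K2CO3, MeOH, 23 °C
Reagents that add atoms: none
Why: Tsuji-type formate hydrogenolysis, in which zerovalent palladium ionises the allylic carbonate to a π-allyl complex and hydride from formate is delivered to the more substituted terminus to give the terminal alkene and erase the carbinol centre, after which basic methanolysis frees the enol.

Step 10
Reactants: 15 7-allyl compound; 16 2-methylbut-2-ene
Product: 17 (1S,5S,7S)-7-epi-nemorosone
Conditions: second-generation Grubbs catalyst (5 mol %), 2-methylbut-2-ene/CH2Cl2, 40 °C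
Reagents that add atoms: none
Why: Olefin cross-metathesis of the monosubstituted alkene with 2-methylbut-2-ene turns allyl into prenyl, while the two trisubstituted prenyl groups can only exchange degenerately; no stereocentre.

Step 11
Reactants: 17 (1S,5S,7S)-7-epi-nemorosone
Product: 21 CNP0215795.1 (target), via C3 radical 18 (not isolated), via alkylperoxyl radical 19 (not isolated), via dioxepanyl peroxyl radical 20 (not isolated)
Conditions: O2 (1 atm), t-BuON=NOt-Bu (10 mol %), PhCF3 (0.002 M), 40 °C, dark
Reagents that add atoms: dioxygen, O=O; dioxygen (second molecule), O=O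
Why: Proposed new method: tert-butoxyl radicals from the hyponitrite abstract the enol hydrogen of 17 to give the delocalised C3 radical 18, which adds 7-exo-trig to C2′ of the endo C7 prenyl group (closing the carbocycle C7–C1′–C2′–C3–C2–C1–C8) with O2 capture at C3′ to give 19, and 19 adds 7-exo-trig to C2″ of the C3 prenyl group (closing the 1,2-dioxepane) with a second O2 capture at C3″ to give 20, which takes the enol hydrogen of another molecule of 17 and so carries the chain. The closest known reaction types are the Mn(OAc)3/O2 oxidative radical cyclization–peroxidation of 1,3-dicarbonyl compounds with alkenes and the cyclization–oxygenation of unsaturated peroxyl radicals, here joined in one chain on a β-diketone enol. C3 can be bonded only on its face syn to C7 because the alkene is delivered by the C7 tether inside the bicycle; at C2′ the alkene should turn its CMe2 end away from the C8 gem-dimethyl/C1 benzoyl flank, which places C3′ on the C4/C6 side as in the target; at C2″ a chair-like transition state with the CMe2 radical terminus pseudo-equatorial is expected to put the hydroperoxypropyl group cis to C1′ on the dioxepane. The step needs C–C ring closure to outrun O2 capture at C3 and peroxyl ring closure to outrun hydrogen transfer: the first rests on the stabilised 1,3-dicarbonyl radical, which adds O2 slowly and reversibly, and on the pre-organised endo alkene, the second on high dilution, which slows the bimolecular hydrogen transfer but not the cyclization. The product has no enol hydrogen left and is therefore not drawn into further chain oxidation.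

**Compound list**
1 | 2,4,6-trihydroxybenzophenone | O=C(c1ccccc1)c1c(O)cc(O)cc1O | starting material
2 | prenyl bromide (1-bromo-3-methylbut-2-ene) | CC(C)=CCBr | starting material
3 | clusiaphenone B, phenyl[2,4,6-trihydroxy-3,5-bis(3-methylbut-2-enyl)phenyl]methanone (achiral) | CC(C)=CCc1c(O)c(CC=C(C)C)c(O)c(C(=O)c2ccccc2)c1O | intermediate
4 | diethyl 2-(propan-2-ylidene)malonate | CCOC(=O)C(=C(C)C)C(=O)OCC | starting material
5 | 2-(propan-2-ylidene)propane-1,3-diol | CC(C)=C(CO)CO | intermediate
6 | 2-(hydroxymethyl)-3-methylbut-2-enal | CC(C)=C(CO)C=O | intermediate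
7 | 2-(bromomethyl)-3-methylbut-2-enal | CC(C)=C(CBr)C=O | intermediate
8 | (6R)-4-benzoyl-6-(2-formyl-3-methylbut-2-enyl)-3,5-dihydroxy-2,6-bis(3-methylbut-2-enyl)cyclohexa-2,4-dien-1-one (dearomatized enal; its C6 becomes C5 of the bicycle) | CC(C)=CC[C@]1(CC(C=O)=C(C)C)C(=O)C(CC=C(C)C)=C(O)C(C(=O)c2ccccc2)=C1O | intermediate
9 | (1S,5S,7S)-1-benzoyl-4-hydroxy-8,8-dimethyl-3,5-bis(3-methylbut-2-enyl)-2,9-dioxobicyclo[3.3.1]non-3-ene-7-carbaldehyde (formyl group endo, on the side of C3) | CC(C)=CC[C@]12C[C@H](C=O)C(C)(C)[C@@](C(=O)c3ccccc3)(C2=O)C(=O)C(CC=C(C)C)=C1O | intermediate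
10 | 1-benzoyl-10-hydroxy-8,8-dimethyl-3,5-bis(3-methylbut-2-enyl)adamantane-2,4,9-trione (C1, C5, C7 as in 9; C3 fixed by the cage; C10–OH as both epimers) | CC(C)=CC[C@]12C[C@@H]3C(O)[C@](CC=C(C)C)(C1=O)C(=O)[C@](C(=O)c1ccccc1)(C2=O)C3(C)C | intermediate
11 | dichlorocerium enolate of 9 (O–CeCl2 on the C4 enolate oxygen; formyl group endo; ring configuration as in 9) | CC(C)=CC[C@]12C[C@H](C=O)C(C)(C)[C@@](C(=O)c3ccccc3)(C2=O)C(=O)C(CC=C(C)C)=C1O[Ce](Cl)Cl | intermediate
12 | (1S,5S,7S)-1-benzoyl-4-hydroxy-7-(1-hydroxyprop-2-enyl)-8,8-dimethyl-3,5-bis(3-methylbut-2-enyl)bicyclo[3.3.1]non-3-ene-2,9-dione (side chain endo; both carbinol epimers) | CC(C)=CC[C@]12C[C@H](C(O)C=C)C(C)(C)[C@@](C(=O)c3ccccc3)(C2=O)C(=O)C(CC=C(C)C)=C1O | intermediate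
13 | bis(methyl carbonate) of 12 (enol O–CO2Me at C4 and allylic O–CO2Me; ring configuration as in 12) | CC(C)=CC[C@]12C[C@H](C(OC(=O)OC)C=C)C(C)(C)[C@@](C(=O)c3ccccc3)(C2=O)C(=O)C(CC=C(C)C)=C1OC(=O)OC | intermediate
14 | enol methyl carbonate of 15 (ring configuration as in 15) | CC(C)=CC[C@]12C[C@H](CC=C)C(C)(C)[C@@](C(=O)c3ccccc3)(C2=O)C(=O)C(CC=C(C)C)=C1OC(=O)OC | intermediate
15 | (1S,5S,7S)-7-allyl-1-benzoyl-4-hydroxy-8,8-dimethyl-3,5-bis(3-methylbut-2-enyl)bicyclo[3.3.1]non-3-ene-2,9-dione (allyl endo) | CC(C)=CC[C@]12C[C@H](CC=C)C(C)(C)[C@@](C(=O)c3ccccc3)(C2=O)C(=O)C(CC=C(C)C)=C1O | intermediate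
16 | 2-methylbut-2-ene | CC=C(C)C | starting material
17 | (1S,5S,7S)-1-benzoyl-4-hydroxy-8,8-dimethyl-3,5,7-tris(3-methylbut-2-enyl)bicyclo[3.3.1]non-3-ene-2,9-dione (7-epi-nemorosone in the configuration the target needs; C7 prenyl endo) | CC(C)=CC[C@]12C[C@H](CC=C(C)C)C(C)(C)[C@@](C(=O)c3ccccc3)(C2=O)C(=O)C(CC=C(C)C)=C1O | intermediate
18 | C3-centred radical of 17 (delocalised over the C2–C3–C4 dicarbonyl unit) | CC(C)=CC[C@]12C[C@H](CC=C(C)C)C(C)(C)[C@@](C(=O)c3ccccc3)(C2=O)C(=O)[C](CC=C(C)C)C1=O | intermediate
19 | tertiary alkylperoxyl radical at C3′ after C3–C2′ bond formation and first O2 capture (C3 prenyl still intact) | CC(C)=CC[C@]12C[C@@H]3C[C@H](C(C)(C)O[O])[C@](CC=C(C)C)(C1=O)C(=O)[C@](C(=O)c1ccccc1)(C2=O)C3(C)C | intermediate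
20 | tertiary peroxyl radical at C3″ of the closed dioxepane after the second O2 capture | CC(C)=CC[C@]12C[C@@H]3C[C@@H]4C(C)(C)OO[C@H](C(C)(C)O[O])C[C@@]4(C1=O)C(=O)[C@](C(=O)c1ccccc1)(C2=O)C3(C)C | intermediate
21 | CNP0215795.1: 17 in which C3 is bonded to C2′, C3′ and C2″ are joined through O–O (1,2-dioxepane) and C3″ carries OOH; C1, C5, C7 as in 17, C3′ on the C4/C6 side of C2′, hydroperoxypropyl group cis to C1′ on the dioxepane | CC(C)=CC[C@]12C[C@@H]3C[C@@H]4C(C)(C)OO[C@H](C(C)(C)OO)C[C@@]4(C1=O)C(=O)[C@](C(=O)c1ccccc1)(C2=O)C3(C)C | target

**Step count and risks**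
Total step count: 11. Longest linear sequence: 10 steps (4 → 21, steps 2–11).

Steps most likely to fail:

1. Step 11 (proposed new method). What may go wrong: oxygen capture at C3 before the carbocycle closes, hydrogen transfer to the first peroxyl radical before it cyclises, or poor facial selectivity in the peroxyl ring closure. The fallback sets out from 17 and returns at 21, and stages the cascade with known chemistry. Compound 17 is oxidised with Mn(OAc)3·2H2O (10 mol %) in AcOH under air at 23 °C, the established aerobic oxidative radical cyclization of 1,3-dicarbonyl compounds by trivalent manganese. This should stop after the first ring closure and oxygen capture, because divalent manganese reduces the peroxyl radical, and give the homoadamantane tertiary hydroperoxide F1 (which may rest as its cyclic peroxyhemiketal). After isolation, its peroxyl radical is regenerated with di-tert-butyl peroxyoxalate under O2 in benzene at 23 °C, the established cyclization–oxygenation of unsaturated hydroperoxides, to give 21.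

2. Step 5. What may go wrong: low enantioselectivity in the C-alkylation, competing O-alkylation, or base-mediated continuation to the bicycle annulated through C3. The fallback sets out from 3 and 7 and returns at 10, and replaces asymmetric catalysis by resolution. Alkylation with LiHMDS in THF at −78 °C without a chiral catalyst gives the racemic dearomatized enal F2. The acid-mediated annulation of step 6 turns it into the racemic adamantane alcohol F3. This is resolved by preparative chromatography on a chiral stationary phase (amylose tris(3,5-dimethylphenylcarbamate)), and the enantiomer identical with 10 is carried on.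

3. Step 9. What may go wrong: hydride delivery to the wrong terminus of the hindered π-allyl complex, β-hydride elimination to a diene, or premature loss of the enol carbonate. The fallback sets out from 10 and returns at 17, and builds the prenyl group by two olefinations instead. Retro-aldol opening of 10 in the presence of methoxymethylenetriphenylphosphorane (Ph3PCH2OMe chloride, KHMDS, THF, −78 → 0 °C) olefinates the liberated aldehyde to the methyl enol ether F4. Hg(OAc)2 in aqueous THF followed by KI unmasks the homologated aldehyde F5. Wittig reaction with isopropylidenetriphenylphosphorane (isopropyltriphenylphosphonium iodide, n-BuLi, THF, 0 °C) gives 17 directly, so that no allylic alcohol, palladium step or metathesis is needed.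

**Further compounds**
F1 | step 11 | homoadamantane tertiary hydroperoxide (C3–C2′ bond closed, C3′–OOH, C3 prenyl intact) | CC(C)=CC[C@]12C[C@@H]3C[C@H](C(C)(C)OO)[C@](CC=C(C)C)(C1=O)C(=O)[C@](C(=O)c1ccccc1)(C2=O)C3(C)C
F2 | step 5 | racemic dearomatized enal (racemate of 8) | CC(C)=CCC1(CC(C=O)=C(C)C)C(=O)C(CC=C(C)C)=C(O)C(C(=O)c2ccccc2)=C1O
F3 | step 5 | racemic adamantane alcohol (racemate of 10) | CC(C)=CCC12CC3C(O)C(CC=C(C)C)(C1=O)C(=O)C(C(=O)c1ccccc1)(C2=O)C3(C)C
F4 | step 9 | methyl enol ether (C7 2-methoxyvinyl compound, endo, E/Z mixture, ring configuration as in 17) | CC(C)=CC[C@]12C[C@H](C=COC)C(C)(C)[C@@](C(=O)c3ccccc3)(C2=O)C(=O)C(CC=C(C)C)=C1O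
F5 | step 9 | homologated aldehyde (C7 2-oxoethyl compound, endo, ring configuration as in 17) | CC(C)=CC[C@]12C[C@H](CC=O)C(C)(C)[C@@](C(=O)c3ccccc3)(C2=O)C(=O)C(CC=C(C)C)=C1O
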